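**Retrosynthetic overview** (2H-chromene numbering: O1, C2, C3=C4, C4a, C5–C8, C8a; ring A = benzene ring, ring B = pyran ring)
1. The feruloyl ester is made last from the (R)-configured primary alcohol at C2–CH2OH; the C2 configuration is selected by a lipase acting on the racemic C2–CH2OAc chromene.
2. Ring B is closed in one operation that makes C2–C3 and C4–C4a: C3/C4 come from vinyl acetate, C2 loses a carboxyl group, C4a loses its hydrogen, and acetic acid is then lost across C3–C4.
3. Enabling feature: O1 makes C2 an aryloxocarbenium carbon once CO2 is removed at the anode, and the ester carbonyl on the C2–CH2O arm holds that cation as a dioxolanylium ion. C4a of ring A is para to the C7 hydroxyl, ortho to O1 and meta to the C6 acetyl, so the arene closes there, and the same C7 hydroxyl later expels the C4 acetate.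
4. The acid precursor comes from 2,4-dihydroxyacetophenone (ring A bought complete), silyl-protected hydroxyacetone and chloroform in a Bargellini three-component reaction, followed by O-acetylation.
5. Ring order: ring A is present from the start; ring B is the only ring formed (step 3); the ferulate ring is bought.

Key step: step 3

Assumption: the lipase of step 4 is taken to hydrolyse the (R)-acetate faster; lipases are used to resolve closely related 2-(hydroxymethyl)-2-methylchromans, but the sense for this substrate has to be confirmed by experiment.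
Remark: 2H-chromenes racemise at C2 under UV light by reversible electrocyclic opening of ring B, so all enantioenriched chromenes (from step 4 onward) are handled with exclusion of light.

**Step 1**
Reactants: 1 1-(2,4-dihydroxyphenyl)ethan-1-one; 2 1-[(tert-butyldimethylsilyl)oxy]propan-2-one; 3 chloroform
Product: 5 rac-2-(4-acetyl-3-hydroxyphenoxy)-3-hydroxy-2-methylpropanoic acid, via silyl ether acid 4 (not isolated)
Conditions: 2 (4 equiv), 3 (3 equiv), powdered NaOH (8 equiv), THF, 0 °C to rt; then 2 M HCl, THF/H2O, rt
Reagents that add atoms: sodium hydroxide, [Na+].[OH-]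
Why: Bargellini three-component reaction, in which trichloromethanide adds to ketone 2, the alkoxide closes to a gem-dichloroepoxide, the more nucleophilic 4-phenoxide of 1 (the 2-oxygen is chelated to the acetyl group) opens it at the tertiary carbon and the acyl chloride is hydrolysed, so the quaternary carbon forms as a racemate and the acid treatment then removes the silyl group.

**Step 2**
Reactants: 5 rac-2-(4-acetyl-3-hydroxyphenoxy)-3-hydroxy-2-methylpropanoic acid
Product: 6 rac-3-acetoxy-2-(4-acetyl-3-hydroxyphenoxy)-2-methylpropanoic acid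
Conditions: Ac2O (1.5 equiv), pyridine, CH2Cl2, 0 °C; aq. NaHCO3, then acidify
Reagents that add atoms: acetic anhydride, CC(=O)OC(C)=O
Why: O-acetylation of the primary alcohol should be much faster than that of the phenol, which is hydrogen-bonded to the ortho acetyl group, and any mixed anhydride at the carboxyl is hydrolysed in the work-up.

**Step 3**
Reactants: 6 rac-3-acetoxy-2-(4-acetyl-3-hydroxyphenoxy)-2-methylpropanoic acid; 7 vinyl acetate
Product: 9 rac-(6-acetyl-7-hydroxy-2-methyl-2H-chromen-2-yl)methyl acetate, via 4-acetoxychroman 8 (not isolated)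
Conditions: undivided cell, graphite anode, Pt cathode, constant current, ca. 2.5 F/mol, 7 (10 equiv), 2,4,6-collidine (1.5 equiv), n-Bu4NPF6 (0.1 M), 3 Å MS, CH2Cl2, 0 °C; evaporate; then DBU (3 equiv), MeCN, 40 °C
Reagents that add atoms: none
Why: Proposed new method: anodic two-electron oxidation of the carboxylate of 6 (Hofer–Moest decarboxylation) should give the aryloxocarbenium ion at C2, held reversibly as a 1,3-dioxolan-2-ylium ion by the neighbouring acetoxy group; vinyl acetate adds through its CH2 terminus (C2–C3 bond) and the acyloxycarbenium ion so formed at C4 alkylates the arene at C4a (C4–C4a bond), a formal cationic [4+2] of the C4a=C8a–O1=C2 oxadiene with the enol ester. The closest known reaction types are the Hofer–Moest generation of alkoxy- and aryloxycarbenium ions from α-oxy acids and the Lewis-acid oxa-Povarov reaction of aryl oxocarbenium ions with alkenes, which has not been run with an electrogenerated, ketone-derived cation and a vinyl ester. Ring B closes in a 6-exo-trig Friedel–Crafts mode. C2 is created as a racemate because the cation is planar, and its configuration is selected afterwards in step 4. The step needs closure at C4a and not at C8, which the substrate secures because C4a is para to the free C7 hydroxyl, ortho to O1 and meta to the acetyl whereas C8 is flanked by two oxygen substituents; it also needs the anode to take the carboxylate before the chelated, acetyl-deactivated phenol ring, and vinyl acetate is chosen because it is neither oxidised at that potential nor polymerised by cations. In the second stage DBU forms the C7 phenoxide, which expels the para-benzylic C4 acetate through a quinone methide that tautomerises to the C3=C4 alkene of 9.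

**Step 4**
Reactants: 9 rac-(6-acetyl-7-hydroxy-2-methyl-2H-chromen-2-yl)methyl acetate
Product: 10 1-[(2R)-7-hydroxy-2-(hydroxymethyl)-2-methyl-2H-chromen-6-yl]ethan-1-one
Conditions: immobilised Candida antarctica lipase B, phosphate buffer pH 7/MTBE, 30 °C, stopped near 50% conversion, dark
Reagents that add atoms: none
Why: Enzymatic kinetic resolution by a lipase (serine hydrolase), whose chiral active site should hydrolyse the primary acetate of the (R)-enantiomer much faster, so the C2 configuration of 10 is selected here while the (S)-enantiomer of 9 stays as its acetate and is removed by chromatography.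

**Step 5**
Reactants: 10 1-[(2R)-7-hydroxy-2-(hydroxymethyl)-2-methyl-2H-chromen-6-yl]ethan-1-one; 11 (E)-3-(4-acetoxy-3-methoxyphenyl)prop-2-enoic acid
Product: 12 [(2R)-6-acetyl-7-hydroxy-2-methyl-2H-chromen-2-yl]methyl (E)-3-(4-acetoxy-3-methoxyphenyl)prop-2-enoate
Conditions: 11 (1.2 equiv), EDC·HCl (1.5 equiv), DMAP (0.2 equiv), CH2Cl2, 0 °C to rt, dark
Reagents that add atoms: none
Why: Steglich esterification, in which the primary alcohol of 10 should be acylated while the C7 phenol, tied up in a hydrogen bond to the C6 acetyl group, is not, and C2 is not touched.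

**Step 6**
Reactants: 12 [(2R)-6-acetyl-7-hydroxy-2-methyl-2H-chromen-2-yl]methyl (E)-3-(4-acetoxy-3-methoxyphenyl)prop-2-enoate
Product: 13 [(2R)-6-acetyl-7-hydroxy-2-methyl-2H-chromen-2-yl]methyl (E)-3-(4-hydroxy-3-methoxyphenyl)prop-2-enoate
Conditions: pyrrolidine (3 equiv), CH2Cl2, 0 °C, dark
Reagents that add atoms: none
Why: Chemoselective aminolysis, since an aryl acetate should be attacked by the amine far faster than the alkyl cinnamate ester, so the ferulate phenol is released without touching the ester or C2.

**Compound list**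
1 | 1-(2,4-dihydroxyphenyl)ethan-1-one | CC(=O)c1ccc(O)cc1O | starting material
2 | 1-[(tert-butyldimethylsilyl)oxy]propan-2-one | CC(=O)CO[Si](C)(C)C(C)(C)C | starting material
3 | chloroform | ClC(Cl)Cl | starting material
4 | rac-2-(4-acetyl-3-hydroxyphenoxy)-3-[(tert-butyldimethylsilyl)oxy]-2-methylpropanoic acid (not isolated) | CC(=O)c1ccc(OC(C)(CO[Si](C)(C)C(C)(C)C)C(=O)O)cc1O | intermediate
5 | rac-2-(4-acetyl-3-hydroxyphenoxy)-3-hydroxy-2-methylpropanoic acid | CC(=O)c1ccc(OC(C)(CO)C(=O)O)cc1O | intermediate
6 | rac-3-acetoxy-2-(4-acetyl-3-hydroxyphenoxy)-2-methylpropanoic acid | CC(=O)OCC(C)(Oc1ccc(C(C)=O)c(O)c1)C(=O)O | intermediate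
7 | vinyl acetate | C=COC(C)=O | starting material
8 | rac-(4-acetoxy-6-acetyl-7-hydroxy-2-methyl-3,4-dihydro-2H-chromen-2-yl)methyl acetate, mixture of C4 epimers (not isolated) | CC(=O)OCC1(C)CC(OC(C)=O)c2cc(C(C)=O)c(O)cc2O1 | intermediate
9 | rac-(6-acetyl-7-hydroxy-2-methyl-2H-chromen-2-yl)methyl acetate | CC(=O)OCC1(C)C=Cc2cc(C(C)=O)c(O)cc2O1 | intermediate
10 | 1-[(2R)-7-hydroxy-2-(hydroxymethyl)-2-methyl-2H-chromen-6-yl]ethan-1-one | OC[C@@]1(C)C=Cc2cc(C(C)=O)c(O)cc2O1 | intermediate
11 | (E)-3-(4-acetoxy-3-methoxyphenyl)prop-2-enoic acid (O-acetylferulic acid) | COc1cc(/C=C/C(=O)O)ccc1OC(C)=O | starting material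
12 | [(2R)-6-acetyl-7-hydroxy-2-methyl-2H-chromen-2-yl]methyl (E)-3-(4-acetoxy-3-methoxyphenyl)prop-2-enoate | COc1cc(/C=C/C(=O)OC[C@@]2(C)C=Cc3cc(C(C)=O)c(O)cc3O2)ccc1OC(C)=O | intermediate
13 | [(2R)-6-acetyl-7-hydroxy-2-methyl-2H-chromen-2-yl]methyl (E)-3-(4-hydroxy-3-methoxyphenyl)prop-2-enoate | COc1cc(/C=C/C(=O)OC[C@@]2(C)C=Cc3cc(C(C)=O)c(O)cc3O2)ccc1O | target

**Totals**
Total steps: 6. Longest linear sequence: 6 steps (1 to 13).

**Steps most likely to fail**

Step 3 (proposed new method). The anode may oxidise the phenolic arene instead of the carboxylate. The cation may lose a proton to an enol ether or be captured by carboxylate before vinyl acetate adds. Ring closure may be slow or take place partly at C8. The fallback uses known reaction types, sets out from 1 and returns at 10, so it replaces steps 1 to 4. Compound 1 is brominated para to the chelated hydroxyl (NBS, MeCN, 0 °C) to 1-(5-bromo-2,4-dihydroxyphenyl)ethan-1-one F1. Suzuki–Miyaura coupling with potassium vinyltrifluoroborate (PdCl2(dppf), Cs2CO3, THF/H2O, 70 °C) should give 1-(5-ethenyl-2,4-dihydroxyphenyl)ethan-1-one F2. A decarboxylative allylic etherification of racemic 4-methyl-4-vinyl-1,3-dioxolan-2-one at the free 4-hydroxyl, catalysed by zerovalent palladium (Pd2(dba)3 with the enantiomer of a chiral phosphoramidite ligand that delivers the R ether, THF, rt), should give 1-[5-ethenyl-2-hydroxy-4-{[(2R)-1-hydroxy-2-methylbut-3-en-2-yl]oxy}phenyl]ethan-1-one F3, with C2 set by the ligand. Ring-closing metathesis with the second-generation Grubbs catalyst RuCl2(=CHPh)(PCy3)(H2IMes) (CH2Cl2, 40 °C, dark) then closes ring B across C3=C4 to give 10.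

Step 4. The lipase may discriminate poorly between the enantiomers because the stereocentre is quaternary and one carbon away from the ester, or it may prefer the wrong enantiomer. The fallback sets out from 9 and returns at 10. Racemic 9 is methanolysed (K2CO3, MeOH, 0 °C) to rac-1-[7-hydroxy-2-(hydroxymethyl)-2-methyl-2H-chromen-6-yl]ethan-1-one F4. Acylation of the primary hydroxyl with (1S)-camphanic chloride (Et3N, DMAP, CH2Cl2, 0 °C) should give two diastereomeric esters: [(2R)-6-acetyl-7-hydroxy-2-methyl-2H-chromen-2-yl]methyl (1S,4R)-4,7,7-trimethyl-3-oxo-2-oxabicyclo[2.2.1]heptane-1-carboxylate F5 and [(2S)-6-acetyl-7-hydroxy-2-methyl-2H-chromen-2-yl]methyl (1S,4R)-4,7,7-trimethyl-3-oxo-2-oxabicyclo[2.2.1]heptane-1-carboxylate F6. These are separated by crystallisation or chromatography, and F5 is cleaved with LiOH (THF/H2O, 0 °C, dark) to 10.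

Step 1. Dichlorocarbene formed from chloroform and hydroxide may attack the electron-rich resorcinol-type ring (Reimer–Tiemann formylation), and ketone 2 may self-condense or lose its silyl group before it is captured. The fallback sets out from 2 and 3 and returns at 4. The two are first joined without hydroxide (DBU, neat CHCl3, rt) to rac-1-[(tert-butyldimethylsilyl)oxy]-3,3,3-trichloro-2-methylpropan-2-ol F7. This carbinol is then treated with 1 and NaOH in DME/H2O (Jocic–Reeve reaction: the gem-dichloroepoxide is opened by the 4-phenoxide at the tertiary carbon) to give 4, and the acid treatment of step 1 leads on to 5.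

**Further compounds**
F1 | step 3 | 1-(5-bromo-2,4-dihydroxyphenyl)ethan-1-one | CC(=O)c1cc(Br)c(O)cc1O
F2 | step 3 | 1-(5-ethenyl-2,4-dihydroxyphenyl)ethan-1-one | CC(=O)c1cc(C=C)c(O)cc1O
F3 | step 3 | 1-[5-ethenyl-2-hydroxy-4-{[(2R)-1-hydroxy-2-methylbut-3-en-2-yl]oxy}phenyl]ethan-1-one | OC[C@@](Oc1cc(O)c(C(C)=O)cc1C=C)(C)C=C
F4 | step 4 | rac-1-[7-hydroxy-2-(hydroxymethyl)-2-methyl-2H-chromen-6-yl]ethan-1-one | OCC1(C)C=Cc2cc(C(C)=O)c(O)cc2O1
F5 | step 4 | [(2R)-6-acetyl-7-hydroxy-2-methyl-2H-chromen-2-yl]methyl (1S,4R)-4,7,7-trimethyl-3-oxo-2-oxabicyclo[2.2.1]heptane-1-carboxylate | CC1(C)[C@@]2(C)CC[C@]1(C(=O)OC[C@@]3(C)C=Cc4cc(C(C)=O)c(O)cc4O3)OC2=O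
F6 | step 4 | [(2S)-6-acetyl-7-hydroxy-2-methyl-2H-chromen-2-yl]methyl (1S,4R)-4,7,7-trimethyl-3-oxo-2-oxabicyclo[2.2.1]heptane-1-carboxylate | CC1(C)[C@@]2(C)CC[C@]1(C(=O)OC[C@]3(C)C=Cc4cc(C(C)=O)c(O)cc4O3)OC2=O
F7 | step 1 | rac-1-[(tert-butyldimethylsilyl)oxy]-3,3,3-trichloro-2-methylpropan-2-ol | CC(O)(CO[Si](C)(C)C(C)(C)C)C(Cl)(Cl)Cl
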